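(The earlier runs and the new flask come from a simulation on assumed constants, noise included.)

| setting | Saturday's | Monday's | autumn | winter |
|---|---|---|---|---|
| Z | 0.67 M | 1.5 M | 1.0 M | 1.0 M |
| D | 200 mM (held) | 200 mM (held) | 200 mM (held) | 200 mM (held) |
| temperature | 0 °C | 18 °C | 5 °C | 30 °C |
| remark | run made earlier | run made earlier |  |  |
| time |  |  | 6.0 min | 6.0 min |

Saturday's run (percent of the Z charged)

| time / min | E / % | Z / % |
|---|---|---|
| 0.417 | 3.0 | 87.7 |
| 1.33 | 19.2 | 64.9 |
| 2.50 | 39.6 | 44.6 |
| 4.00 | 59.2 | 27.1 |

Monday's run (percent of the Z charged)

| time / s | E / % | Z / % |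
|---|---|---|
| 25.0 | 3.7 | 37.6 |
| 60.0 | 10.3 | 9.3 |
| 80.0 | 13.1 | 4.5 |
| 120 | 18.1 | 0.3 |

(scatter of a reading: 0.3 percentage points)

- percent here means Z units held: one G counts as two
- at the start none of D is in solution

- which of the two there is more of at the end, counted by the Z in each, autumn (E / G)
- which of the two there is more of at the end, counted by the Z in each, winter (E / G)
- E at the end, in percent of the Z charged, autumn
- E at the end, in percent of the Z charged, winter

Monday's run gave me the one figure I carried. Between its first and last readings E grew by 0.136 M/min on average, and I called this pace the delivery: the molar E per minute that I took D to feed. Z itself fell away first order, at 0.328 /min on Saturday's readings and 2.32 /min on Monday's. Carrying the logarithm in a straight line through temperature, which for winter meant going beyond Monday's run, I took 0.564 /min for autumn and 8.53 /min for winter.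

Then I kept books on the Z. While Z is lost faster than the delivery, I booked the delivery to E and the surplus to G; after the hand-over, when the two paces are equal, I booked the Z lost to E. For autumn I reckoned the hand-over at 2.52 min. By then my books had E at 34.3% of the charge and 24.2% still as Z. For the end they had 3.39% as Z, so they closed at E 55.1% and G 41.5%. For winter I reckoned the hand-over at 0.485 min, and those books closed at E 8.22% and G 91.8%.

The forecast said E for autumn with 52% (42% to 62%), and G for winter with 12% (7% to 19%), on the ground that “E is limited by D dissolving”. My autumn figure stood above its number and my winter figure below.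

The flask gave E 58.3% against G 38.3% in autumn, 6.3 percentage points above the forecast, and E 11.6% against G 88.4% in winter, within its range.

    Z → Q (k = 0.00966 /s, Ea = 73.0 kJ/mol)
    X + Q → E (k = 0.836 /M/s, Ea = 47.0 kJ/mol)
    2 Q → G (k = 0.0985 /M/s, Ea = 63.0 kJ/mol)
    D ⇌ X, rate k4*(csat - [X]) (kL = 0.0149 /s)
    (constants at 5 °C)

Winter's E stands so far below autumn's because of the temperature: with that difference taken away, the winter flask run at 5 °C gives 58.3%. Winter's 0.116 M of E equals 0.852 min of delivery, longer than my hand-over time. With 1.7 M of Z in the winter flask, that stretch of delivery gives 6.82% of the charge; the computed result is 7.55%.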